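The cycloheptenone ring of this cis-fused hydroazulenone is disconnected as a [5+2] cycloaddition between a two-carbon unit (C8 and C8a, azulene locants) and a five-carbon unit (C3a to C7). The step exploits the 4-methoxybenzoate on C4: placed on the neighbouring propargylic carbon of a 3-acyloxy-1,4-enyne, it is the migrating group that turns the enyne into the five-carbon partner. The precursor is an open-chain enyne ester whose alkyne bears the C3 carbinol and a tethered tetrasubstituted allene. One operation, catalysed by [Rh(cod)2]BF4, shifts the ester to C4, forms C3a–C8a and C7–C8, closes both rings and sets quaternary C8a. Ozonolysis, hydroxyl-directed hydrogenation and dehydrogenation complete the target.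

Key step: step 11

Remark: locants in the Why lines are the azulene locants of the target (C3 carbinol, C3a and C8a ring fusion, C4 ester carbon, C6 methyl-bearing carbon, C8 ketone); the ester-bearing propargylic carbon of the cycloaddition precursor becomes sp2 in the key step and is therefore carried as both epimers, and 2-methylpent-3-yn-2-ol and ethyl 4-methyl-3-oxopentanoate are taken as purchasable.

Step 1
Reactants: 1 2-methylpent-3-yn-2-ol; 2 triethyl orthoacetate
Product: 3 ethyl 3,5-dimethylhexa-3,4-dienoate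
Conditions: EtCO2H (cat.), neat, 140 °C, EtOH distilled off
Reagents that add atoms: none
Why: Johnson orthoester Claisen rearrangement, in which the mixed ketene acetal of the tertiary propargylic alcohol should undergo the [3,3] shift onto the alkyne and give the β-allenic ester with the tetrasubstituted allene in place (no stereocentre).

Step 2
Reactants: 3 ethyl 3,5-dimethylhexa-3,4-dienoate
Product: 4 3,5-dimethylhexa-3,4-dien-1-ol
Conditions: LiAlH4, Et2O, 0 °C
Reagents that add atoms: none
Why: Hydride reduction of the ester to the primary alcohol; the isolated allene should be inert to LiAlH4.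

Step 3
Reactants: 4 3,5-dimethylhexa-3,4-dien-1-ol
Product: 5 6-bromo-2,4-dimethylhexa-2,3-diene
Conditions: CBr4, PPh3, CH2Cl2, 0 °C
Reagents that add atoms: carbon tetrabromide, BrC(Br)(Br)Br
Why: Appel bromination of the primary alcohol under neutral conditions that should leave the allene untouched.

Step 4
Reactants: 6 ethyl 4-methyl-3-oxopentanoate
Product: 7 ethyl (2Z)-4-methyl-3-{[(trifluoromethyl)sulfonyl]oxy}pent-2-enoate
Conditions: Tf2O, aq LiOH, hexane, 5 °C
Reagents that add atoms: trifluoromethanesulfonic anhydride, O=S(=O)(OS(=O)(=O)C(F)(F)F)C(F)(F)F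
Why: Enol triflate formation by O-sulfonylation of the lithium-chelated Z enolate of the β-keto ester, which should place the triflate cis to the ester.

Step 5
Reactants: 5 6-bromo-2,4-dimethylhexa-2,3-diene; 7 ethyl (2Z)-4-methyl-3-{[(trifluoromethyl)sulfonyl]oxy}pent-2-enoate
Product: 9 ethyl (2E)-6,8-dimethyl-3-(propan-2-yl)nona-2,6,7-trienoate, via Grignard reagent 8 (not isolated)
Conditions: Mg, THF, 25 °C; then 7, Fe(acac)3 (5 mol %), THF/NMP, −30 °C
Reagents that add atoms: none
Why: Fe(acac)3-catalysed Kumada-type cross-coupling of the alkyl Grignard reagent with the β-triflyloxy enoate, which should run with retention of alkene geometry and so fix the new chain cis to the ester (2E).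

Step 6
Reactants: 9 ethyl (2E)-6,8-dimethyl-3-(propan-2-yl)nona-2,6,7-trienoate
Product: 10 (2E)-6,8-dimethyl-3-(propan-2-yl)nona-2,6,7-trien-1-ol
Conditions: iBu2AlH (2.2 equiv), CH2Cl2, −78 °C
Reagents that add atoms: none
Why: 1,2-Reduction of the enoate to the allylic alcohol, which should leave the alkene geometry and the allene unchanged.

Step 7
Reactants: 10 (2E)-6,8-dimethyl-3-(propan-2-yl)nona-2,6,7-trien-1-ol
Product: 11 [(2R,3R)-3-(3,5-dimethylhexa-3,4-dien-1-yl)-3-(propan-2-yl)oxiran-2-yl]methanol
Conditions: Ti(OiPr)4 (10 mol %), D-(−)-diethyl tartrate (12 mol %), t-BuOOH, 4 Å MS, CH2Cl2, −20 °C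
Reagents that add atoms: tert-butyl hydroperoxide, CC(C)(C)OO
Why: Sharpless asymmetric epoxidation, in which the Ti(OiPr)4/tartrate complex epoxidises only the allylic alcohol and the D-(−)-tartrate should deliver oxygen to the face that makes the fully substituted epoxide carbon (the later C3 carbinol) R.

Step 8
Reactants: 11 [(2R,3R)-3-(3,5-dimethylhexa-3,4-dien-1-yl)-3-(propan-2-yl)oxiran-2-yl]methanol
Product: 12 (2S,3R)-2-(chloromethyl)-3-(3,5-dimethylhexa-3,4-dien-1-yl)-3-(propan-2-yl)oxirane
Conditions: PPh3, CCl4, NaHCO3, reflux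
Reagents that add atoms: carbon tetrachloride, ClC(Cl)(Cl)Cl
Why: Appel chlorination of the primary alcohol, which should leave both epoxide centres untouched (the descriptor at C2 changes only through the priority of CH2Cl).

Step 9
Reactants: 12 (2S,3R)-2-(chloromethyl)-3-(3,5-dimethylhexa-3,4-dien-1-yl)-3-(propan-2-yl)oxirane
Product: 13 (3R)-6,8-dimethyl-3-(propan-2-yl)nona-6,7-dien-1-yn-3-ol
Conditions: n-BuLi (3.2 equiv), THF, −78 to −20 °C; aq NH4Cl
Reagents that add atoms: none
Why: Base-induced double elimination of the 2,3-epoxy chloride (α-lithiation, epoxide opening to the chloroalkenyl alkoxide, loss of HCl) should give the terminal propargylic alcohol, and because the C–O bond at the fully substituted carbon is never broken its configuration is kept.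

Step 10
Reactants: 13 (3R)-6,8-dimethyl-3-(propan-2-yl)nona-6,7-dien-1-yn-3-ol; 14 2-methylprop-2-enal; 15 4-methoxybenzoyl chloride
Product: 17 (3RS,6R)-6-hydroxy-2,9,11-trimethyl-6-(propan-2-yl)dodeca-1,9,10-trien-4-yn-3-yl 4-methoxybenzoate, via dilithium diolate 16 (not isolated)
Conditions: n-BuLi (2.05 equiv), THF, −78 °C; 14; then 15 (1.0 equiv), −78 to 0 °C
Reagents that add atoms: none
Why: 1,2-Addition of the lithium acetylide to the enal followed by chemoselective O-acylation of the less hindered secondary alkoxide; the new ester-bearing centre (later C5) forms without control and is carried as both epimers.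

Step 11
Reactants: 17 (3RS,6R)-6-hydroxy-2,9,11-trimethyl-6-(propan-2-yl)dodeca-1,9,10-trien-4-yn-3-yl 4-methoxybenzoate
Product: 18 (3R,8aR)-3-hydroxy-6,8a-dimethyl-3-(propan-2-yl)-8-(propan-2-ylidene)-1,2,3,7,8,8a-hexahydroazulen-4-yl 4-methoxybenzoate
Conditions: [Rh(cod)2]BF4 (5 mol %), P[OCH(CF3)2]3 (10 mol %), CH2Cl2 (0.01 M), 40 °C
Reagents that add atoms: none
Why: Cationic monovalent rhodium should activate the alkyne so that the electron-rich 4-methoxybenzoyloxy group shifts 1,2 from the propargylic carbon (later C5) to the adjacent alkyne carbon (later C4), and the resulting rhodacyclohexadiene (Rh bound to vinylic C3a and allylic C7) is intercepted by the tethered allene, whose internal π bond inserts into the Rh–C3a bond (C3a–C8a) before reductive elimination joins C7 to C8. The reaction type is the [5+2] cycloaddition of 3-acyloxy-1,4-enynes with tethered alkynes or alkenes under 1,2-acyloxy migration, applied here to an enyne ester tethered through its alkyne terminus to an allene; the allene/vinylcyclopropane [5+2] cycloaddition is the closest analogy for the two-carbon partner. The cyclopentane closes by 5-exo carbometalation of the proximal allene bond and the cycloheptadiene by C(sp2)–C(sp3) reductive elimination from an eight-membered rhodacycle. The only new stereocentre, quaternary C8a, is set by the C3 carbinol: allylic 1,3-strain with the migrated aroyloxy group on C4 keeps the isopropyl group of C3 pseudo-axial in the chair-like insertion transition state, so C8 should be delivered cis to isopropyl and the methyl group cis to the hydroxyl. The step needs the 1,2- rather than the 1,3-acyloxy shift and reaction at the internal allene bond; the donor-substituted aroyl group and the oxygenated alkyne terminus should secure the former, the gem-dimethyl allene terminus the latter.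

Step 12
Reactants: 18 (3R,8aR)-3-hydroxy-6,8a-dimethyl-3-(propan-2-yl)-8-(propan-2-ylidene)-1,2,3,7,8,8a-hexahydroazulen-4-yl 4-methoxybenzoate
Product: 19 (3R,8aS)-3-hydroxy-6,8a-dimethyl-8-oxo-3-(propan-2-yl)-1,2,3,7,8,8a-hexahydroazulen-4-yl 4-methoxybenzoate
Conditions: O3 (1.0 equiv, Sudan Red 7B end point), pyridine, CH2Cl2, −78 °C; then PPh3
Reagents that add atoms: ozone, [O-][O+]=O
Why: Ozonolysis, in which the electrophilic ozone should pick the tetrasubstituted all-alkyl exocyclic alkene over the acyloxy-deactivated ring diene and unveil the C8 ketone (the 8a descriptor changes only through priorities).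

Step 13
Reactants: 19 (3R,8aS)-3-hydroxy-6,8a-dimethyl-8-oxo-3-(propan-2-yl)-1,2,3,7,8,8a-hexahydroazulen-4-yl 4-methoxybenzoate
Product: 20 (3R,3aR,4S,6RS,8aS)-3-hydroxy-6,8a-dimethyl-8-oxo-3-(propan-2-yl)decahydroazulen-4-yl 4-methoxybenzoate
Conditions: H2 (1–5 bar), [Ir(cod)(PCy3)(py)]PF6 (10 mol %), CH2Cl2, 0 to 25 °C
Reagents that add atoms: none
Why: Hydroxyl-directed homogeneous hydrogenation, in which the C3 hydroxyl binds the cationic monovalent iridium centre so that both hydrogens should add to C3a=C4 from the hydroxyl face, setting C3a (R), C4 (S) and the cis ring fusion, while C5=C6 is reduced without control (C6 epimers).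

Step 14
Reactants: 20 (3R,3aR,4S,6RS,8aS)-3-hydroxy-6,8a-dimethyl-8-oxo-3-(propan-2-yl)decahydroazulen-4-yl 4-methoxybenzoate
Product: 21 (3R,3aR,4S,8aS)-3-hydroxy-6,8a-dimethyl-8-oxo-3-(propan-2-yl)-1,2,3,3a,4,5,8,8a-octahydroazulen-4-yl 4-methoxybenzoate
Conditions: 2-iodoxybenzoic acid (IBX, 2.5 equiv), DMSO/toluene (1:2), 70 °C
Reagents that add atoms: none
Why: IBX dehydrogenation of the ketone through its enol; only C7 bears α-hydrogens (C8a is quaternary), so the C6=C7 enone should form regiospecifically and both C6 epimers converge on the target.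

Compound list
1 | 2-methylpent-3-yn-2-ol | CC#CC(C)(C)O | starting material
2 | triethyl orthoacetate | CC(OCC)(OCC)OCC | starting material
3 | ethyl 3,5-dimethylhexa-3,4-dienoate | CCOC(=O)CC(C)=C=C(C)C | intermediate
4 | 3,5-dimethylhexa-3,4-dien-1-ol | OCCC(C)=C=C(C)C | intermediate
5 | 6-bromo-2,4-dimethylhexa-2,3-diene | BrCCC(C)=C=C(C)C | intermediate
6 | ethyl 4-methyl-3-oxopentanoate | CCOC(=O)CC(=O)C(C)C | starting material
7 | ethyl (2Z)-4-methyl-3-{[(trifluoromethyl)sulfonyl]oxy}pent-2-enoate | CCOC(=O)/C=C(\OS(=O)(=O)C(F)(F)F)C(C)C | intermediate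
8 | (3,5-dimethylhexa-3,4-dien-1-yl)magnesium bromide | CC(C)=C=C(C)CC[Mg]Br | intermediate
9 | ethyl (2E)-6,8-dimethyl-3-(propan-2-yl)nona-2,6,7-trienoate | CCOC(=O)/C=C(\CCC(C)=C=C(C)C)C(C)C | intermediate
10 | (2E)-6,8-dimethyl-3-(propan-2-yl)nona-2,6,7-trien-1-ol | OC/C=C(\CCC(C)=C=C(C)C)C(C)C | intermediate
11 | [(2R,3R)-3-(3,5-dimethylhexa-3,4-dien-1-yl)-3-(propan-2-yl)oxiran-2-yl]methanol | OC[C@H]1O[C@]1(CCC(C)=C=C(C)C)C(C)C | intermediate
12 | (2S,3R)-2-(chloromethyl)-3-(3,5-dimethylhexa-3,4-dien-1-yl)-3-(propan-2-yl)oxirane | ClC[C@H]1O[C@]1(CCC(C)=C=C(C)C)C(C)C | intermediate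
13 | (3R)-6,8-dimethyl-3-(propan-2-yl)nona-6,7-dien-1-yn-3-ol | C#C[C@@](O)(CCC(C)=C=C(C)C)C(C)C | intermediate
14 | 2-methylprop-2-enal | CC(=C)C=O | starting material
15 | 4-methoxybenzoyl chloride | COc1ccc(cc1)C(Cl)=O | starting material
16 | dilithium (3RS,6R)-2,9,11-trimethyl-6-(propan-2-yl)dodeca-1,9,10-trien-4-yne-3,6-diolate | [Li+].[Li+].[O-]C(C#C[C@@]([O-])(CCC(C)=C=C(C)C)C(C)C)C(C)=C | intermediate
17 | (3RS,6R)-6-hydroxy-2,9,11-trimethyl-6-(propan-2-yl)dodeca-1,9,10-trien-4-yn-3-yl 4-methoxybenzoate | COc1ccc(cc1)C(=O)OC(C#C[C@@](O)(CCC(C)=C=C(C)C)C(C)C)C(C)=C | intermediate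
18 | (3R,8aR)-3-hydroxy-6,8a-dimethyl-3-(propan-2-yl)-8-(propan-2-ylidene)-1,2,3,7,8,8a-hexahydroazulen-4-yl 4-methoxybenzoate | COc1ccc(cc1)C(=O)OC1=C2[C@](O)(C(C)C)CC[C@]2(C)C(=C(C)C)CC(C)=C1 | intermediate
19 | (3R,8aS)-3-hydroxy-6,8a-dimethyl-8-oxo-3-(propan-2-yl)-1,2,3,7,8,8a-hexahydroazulen-4-yl 4-methoxybenzoate | COc1ccc(cc1)C(=O)OC1=C2[C@](O)(C(C)C)CC[C@]2(C)C(=O)CC(C)=C1 | intermediate
20 | (3R,3aR,4S,6RS,8aS)-3-hydroxy-6,8a-dimethyl-8-oxo-3-(propan-2-yl)decahydroazulen-4-yl 4-methoxybenzoate | COc1ccc(C(=O)O[C@H]2CC(C)CC(=O)[C@@]3(C)CC[C@@](O)(C(C)C)[C@@H]23)cc1 | intermediate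
21 | (3R,3aR,4S,8aS)-3-hydroxy-6,8a-dimethyl-8-oxo-3-(propan-2-yl)-1,2,3,3a,4,5,8,8a-octahydroazulen-4-yl 4-methoxybenzoate | COc1ccc(C(=O)O[C@H]2CC(C)=CC(=O)[C@@]3(C)CC[C@@](O)(C(C)C)[C@@H]23)cc1 | target

Total step count: 14. Longest linear sequence: 13 steps (steps 1–3 and 5–14, from 2-methylpent-3-yn-2-ol); step 4 is a one-step side branch.

Steps most likely to fail

Step 11. The 1,2-shift of the aroyloxy group on the internal alkyne may lose to the [3,3] shift to an allenyl ester, or the rhodacycle may collapse in a Rautenstrauch-type ring closure before the hindered allene inserts. Poor facial selectivity at C8a is a further risk that this fallback does not address. The fallback takes the migrating role away from the ester of the target and gives it to a stronger donor ester, which is exchanged once both rings are set. It sets out from the dilithium diolate 16, which would be acylated with 4-(dimethylamino)benzoyl chloride to the enyne 4-(dimethylamino)benzoate F1. The same cycloaddition should give the bicyclic dienyl ester F2, ozonolysis the ketone F3 and directed hydrogenation the saturated ester F4. K2CO3 in MeOH would cleave the ester to the hydroxy ketone F5, and acylation of its secondary hydroxyl with 15 (pyridine, DMAP, CH2Cl2) comes back to the route at 20.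

Step 12. Over-oxidation is the risk: ozone may also attack the ring diene, whose 5,6-alkene is conjugated with the enol ester. The fallback changes the order of events and sets out from 18. Hydroxyl-directed hydrogenation with [Rh(nbd)(dppb)]BF4 (nbd = norbornadiene, dppb = 1,4-bis(diphenylphosphino)butane) and H2 (50 bar), a catalyst that should not touch an undirected tetrasubstituted alkene, would first saturate the ring diene to the isopropylidene compound F6. Ozonolysis of its only remaining alkene then comes back at 20.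

Step 13. The iridium hydride may isomerise the 1,3-diene, which loses the hydroxyl-directed delivery to C3a, or the catalyst may be held as an inert diene complex, so that reduction stalls or the ring fusion is scrambled. The fallback removes the diene before the reduction and sets out from 19. Catalytic DBU (CH2Cl2, 0 °C) should move the 5,6-alkene into conjugation with the ketone by kinetic protonation at C5, giving the enone enol ester F7. Its now isolated tetrasubstituted enol ester, flanked by the C3 hydroxyl, would be hydrogenated under hydroxyl direction with [Rh(nbd)(dppb)]BF4 and H2, which comes back to the route at the target 21; any over-reduced material is 20 and passes through step 14.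

Further compounds
F1 | step 11 | (3RS,6R)-6-hydroxy-2,9,11-trimethyl-6-(propan-2-yl)dodeca-1,9,10-trien-4-yn-3-yl 4-(dimethylamino)benzoate | CN(C)c1ccc(cc1)C(=O)OC(C#C[C@@](O)(CCC(C)=C=C(C)C)C(C)C)C(C)=C
F2 | step 11 | (3R,8aR)-3-hydroxy-6,8a-dimethyl-3-(propan-2-yl)-8-(propan-2-ylidene)-1,2,3,7,8,8a-hexahydroazulen-4-yl 4-(dimethylamino)benzoate | CN(C)c1ccc(cc1)C(=O)OC1=C2[C@](O)(C(C)C)CC[C@]2(C)C(=C(C)C)CC(C)=C1
F3 | step 11 | (3R,8aS)-3-hydroxy-6,8a-dimethyl-8-oxo-3-(propan-2-yl)-1,2,3,7,8,8a-hexahydroazulen-4-yl 4-(dimethylamino)benzoate | CN(C)c1ccc(cc1)C(=O)OC1=C2[C@](O)(C(C)C)CC[C@]2(C)C(=O)CC(C)=C1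
F4 | step 11 | (3R,3aR,4S,6RS,8aS)-3-hydroxy-6,8a-dimethyl-8-oxo-3-(propan-2-yl)decahydroazulen-4-yl 4-(dimethylamino)benzoate | CN(C)c1ccc(C(=O)O[C@H]2CC(C)CC(=O)[C@@]3(C)CC[C@@](O)(C(C)C)[C@@H]23)cc1
F5 | step 11 | (3R,3aR,4S,6RS,8aS)-3,4-dihydroxy-6,8a-dimethyl-3-(propan-2-yl)octahydroazulen-8(1H)-one (locants as in 20) | O[C@H]1CC(C)CC(=O)[C@@]2(C)CC[C@@](O)(C(C)C)[C@@H]12
F6 | step 12 | (3R,3aR,4S,6RS,8aS)-3-hydroxy-6,8a-dimethyl-3-(propan-2-yl)-8-(propan-2-ylidene)decahydroazulen-4-yl 4-methoxybenzoate | COc1ccc(C(=O)O[C@H]2CC(C)CC(=C(C)C)[C@@]3(C)CC[C@@](O)(C(C)C)[C@@H]23)cc1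
F7 | step 13 | (3R,8aS)-3-hydroxy-6,8a-dimethyl-8-oxo-3-(propan-2-yl)-1,2,3,5,8,8a-hexahydroazulen-4-yl 4-methoxybenzoate | COc1ccc(cc1)C(=O)OC1=C2[C@](O)(C(C)C)CC[C@]2(C)C(=O)C=C(C)C1
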